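## Retrosynthetic overview

1. Locants follow the 15-oxabicyclo[10.2.1]pentadec-5-ene name of target 22 (C1 carries the methyl group, C8 the isopropenyl group, C12 the ring hydrogen, O15 is the bridge). The 14-membered ring is closed last from iodide 20 and CO in one radical step that forms C2–C3 and C3–C4 (C3 is the CO carbon); loss of PhSO2• gives the C5=C6 E-alkene.
2. C11–C12 comes from a radical union of furanone 10 (as its enol silane) with iodomethyl ketone 5, anti to the silyloxymethyl group. C5–C6 comes from hydroxyalkylation of methyl acrylate, which supplies C4, C5 and the ester.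
3. The furanone ring is formed first (O15–C12 and the C13 ketone) by gold-catalysed oxidation of alkynol 9. Its C1 centre comes from (S)-2-methylglycidol; C12 and C13 come from lithium acetylide.
4. The C8 centre and C6–C10 come from rhodium-catalysed asymmetric isopropenyl addition to 5,6-dihydro-2H-pyran-2-one; LiCH2I then adds C11.
5. Ring order: dihydrofuran-3(2H)-one ring (step 5), then the 14-membered carbocycle (step 12).

Assumption: (S)-BINAP on rhodium delivers the alkenyl group to lactone 1 with the facial sense known for cyclohex-2-enone, giving (S)-3.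

## Route

Step 1
Reactants: 1 5,6-dihydro-2H-pyran-2-one; 2 potassium trifluoro(prop-1-en-2-yl)borate
Product: 3 (4S)-4-(prop-1-en-2-yl)tetrahydro-2H-pyran-2-one
Conditions: [Rh(cod)2]PF6 (3 mol %), (S)-BINAP (3.3 mol %), toluene/H2O (10:1), 105 °C
Reagents that add atoms: none
Why: Hayashi–Miyaura rhodium-catalysed asymmetric 1,4-addition of the alkenyl trifluoroborate to the unsaturated lactone, in which the (S)-BINAP–rhodium alkenyl species inserts one face of the enoate and sets C8 as S before water protonates the rhodium enolate.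

Step 2
Reactants: 3 (4S)-4-(prop-1-en-2-yl)tetrahydro-2H-pyran-2-one; 4 diiodomethane
Product: 5 (4S)-6-hydroxy-1-iodo-4-(prop-1-en-2-yl)hexan-2-one
Conditions: MeLi·LiBr (1.4 equiv, slow addition to 3 + 4), THF/Et2O, −78 °C; then AcOH, −78 °C
Reagents that add atoms: none
Why: Nucleophilic acyl substitution of the lactone by the carbenoid LiCH2I (Barluenga-type halomethyl ketone synthesis), in which the tetrahedral lithium alkoxide survives at −78 °C so that only one carbenoid adds, and the C8 centre is not enolisable and stays untouched.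

Step 3
Reactants: 6 (S)-2-methylglycidol
Product: 7 tert-butyl{[(2R)-2-methyloxiran-2-yl]methoxy}diphenylsilane
Conditions: TBDPSCl, imidazole, CH2Cl2, 0 °C to rt
Reagents that add atoms: tert-butyl(chloro)diphenylsilane, CC(C)(C)[Si](Cl)(c1ccccc1)c1ccccc1
Why: Standard silylation of the primary alcohol, which installs the bulky group that later directs step 6 and leaves the chiral-pool C1 centre untouched (the descriptor changes only through CIP priorities).

Step 4
Reactants: 7 tert-butyl{[(2R)-2-methyloxiran-2-yl]methoxy}diphenylsilane; 8 lithium acetylide–ethylenediamine complex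
Product: 9 (2R)-1-[(tert-butyldiphenylsilyl)oxy]-2-methylpent-4-yn-2-ol
Conditions: 8 (3 equiv), DMSO, rt; then H2O
Reagents that add atoms: none
Why: SN2 opening of the 2,2-disubstituted epoxide at its CH2 carbon by acetylide, which does not break the C–O bond at the quaternary carbon and so retains the configuration of the tertiary carbinol.

Step 5
Reactants: 9 (2R)-1-[(tert-butyldiphenylsilyl)oxy]-2-methylpent-4-yn-2-ol
Product: 10 (5R)-5-{[(tert-butyldiphenylsilyl)oxy]methyl}-5-methyldihydrofuran-3(2H)-one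
Conditions: Ph3PAuNTf2 (5 mol %), 3,5-dichloropyridine N-oxide (2 equiv), MsOH (1.2 equiv), ClCH2CH2Cl, rt
Reagents that add atoms: 3,5-dichloropyridine N-oxide, [O-][n+]1cc(Cl)cc(Cl)c1
Why: Gold-catalysed alkyne oxidation (Zhang dihydrofuran-3-one synthesis), in which the N-oxide delivers oxygen to the internal alkyne carbon and the α-oxo gold carbene at the terminal carbon is trapped by the tertiary hydroxyl in a five-membered O–H insertion that does not involve the stereocentre.

Step 6
Reactants: 10 (5R)-5-{[(tert-butyldiphenylsilyl)oxy]methyl}-5-methyldihydrofuran-3(2H)-one; 5 (4S)-6-hydroxy-1-iodo-4-(prop-1-en-2-yl)hexan-2-one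
Product: 12 (2S,5R)-5-{[(tert-butyldiphenylsilyl)oxy]methyl}-2-[(4S)-6-hydroxy-2-oxo-4-(prop-1-en-2-yl)hexyl]-5-methyldihydrofuran-3(2H)-one, via trimethylsilyl enol ether 11 (not isolated)
Conditions: Me3SiOTf, Et3N, CH2Cl2, 0 °C; then 5 (0.5 equiv), Et3B (0.3 equiv)/air, 2,6-lutidine, CH2Cl2 (1 M), 0 °C to rt; aq. citric acid
Reagents that add atoms: trimethylsilyl triflate, C[Si](C)(C)OS(=O)(=O)C(F)(F)F (its silyl group is carried only by 11)
Why: Soft enolisation gives the enol silane toward the oxygen-bearing C12 (C14 is neopentyl-like), and Et3B/O2-initiated atom-transfer radical addition (Kharasch type) of the α-keto radical from 5 to C12 takes place anti to the large silyloxymethyl group, which sets C12 as S with C11 trans to C2, while iodine transfer and loss of Me3SiI give the 1,4-diketone without base and the high concentration of 11 outruns 6-endo closure of the radical onto its own isopropenyl group.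

Step 7
Reactants: 12 (2S,5R)-5-{[(tert-butyldiphenylsilyl)oxy]methyl}-2-[(4S)-6-hydroxy-2-oxo-4-(prop-1-en-2-yl)hexyl]-5-methyldihydrofuran-3(2H)-one
Product: 13 (3S)-6-[(2S,5R)-5-{[(tert-butyldiphenylsilyl)oxy]methyl}-5-methyl-3-oxotetrahydrofuran-2-yl]-5-oxo-3-(prop-1-en-2-yl)hexanal
Conditions: Dess–Martin periodinane, CH2Cl2, 0 °C to rt
Reagents that add atoms: none
Why: Dess–Martin oxidation of the only primary alcohol (the cyclic hemiketal form cannot be oxidised and drains through the open form) under non-basic conditions that leave the epimerisable C12 centre untouched.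

Step 8
Reactants: 13 (3S)-6-[(2S,5R)-5-{[(tert-butyldiphenylsilyl)oxy]methyl}-5-methyl-3-oxotetrahydrofuran-2-yl]-5-oxo-3-(prop-1-en-2-yl)hexanal; 14 methyl acrylate
Product: 15 methyl 2-{(3S)-6-[(2S,5R)-5-{[(tert-butyldiphenylsilyl)oxy]methyl}-5-methyl-3-oxotetrahydrofuran-2-yl]-1-hydroxy-5-oxo-3-(prop-1-en-2-yl)hexyl}prop-2-enoate
Conditions: 14 (5 equiv), DABCO (1 equiv), MeOH, rt, 48 h
Reagents that add atoms: none
Why: Morita–Baylis–Hillman reaction of the aldehyde (the ketones are much less reactive) with methyl acrylate, where the new carbinol centre forms as a mixture that is irrelevant because this carbon becomes sp2 in step 12, and DABCO is too weak a base to epimerise C12.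

Step 9
Reactants: 15 methyl 2-{(3S)-6-[(2S,5R)-5-{[(tert-butyldiphenylsilyl)oxy]methyl}-5-methyl-3-oxotetrahydrofuran-2-yl]-1-hydroxy-5-oxo-3-(prop-1-en-2-yl)hexyl}prop-2-enoate
Product: 17 methyl 2-{(3R)-6-[(2S,5R)-5-{[(tert-butyldiphenylsilyl)oxy]methyl}-5-methyl-3-oxotetrahydrofuran-2-yl]-5-oxo-1-(phenylsulfonyl)-3-(prop-1-en-2-yl)hexyl}prop-2-enoate, via allylic acetate 16 (not isolated)
Conditions: Ac2O, Et3N, DMAP (cat.), CH2Cl2, 0 °C; evaporate; then DABCO (1 equiv), PhSO2Na (1.5 equiv), THF/H2O, rt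
Reagents that add atoms: acetic anhydride, CC(=O)OC(C)=O (its acetyl group is carried only by 16); sodium benzenesulfinate, [Na+].[O-]S(=O)c1ccccc1
Why: Acetylation followed by DABCO-mediated SN2′–SN2′ allylic substitution (DABCO adds to the acrylate terminus and expels acetate, then sulfinate adds to the terminus of the allylammonium salt and expels DABCO), which gives the secondary allyl sulfone with the terminal methylene intact and a sulfonyl-bearing carbon whose configuration is erased in step 12.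

Step 10
Reactants: 17 methyl 2-{(3R)-6-[(2S,5R)-5-{[(tert-butyldiphenylsilyl)oxy]methyl}-5-methyl-3-oxotetrahydrofuran-2-yl]-5-oxo-1-(phenylsulfonyl)-3-(prop-1-en-2-yl)hexyl}prop-2-enoate
Product: 18 methyl 2-{(3R)-6-[(2S,5R)-5-(hydroxymethyl)-5-methyl-3-oxotetrahydrofuran-2-yl]-5-oxo-1-(phenylsulfonyl)-3-(prop-1-en-2-yl)hexyl}prop-2-enoate
Conditions: HF·pyridine, pyridine, THF, 0 °C to rt
Reagents that add atoms: none
Why: Fluoride-mediated cleavage of the silyl ether under buffered, weakly acidic conditions that neither isomerise the allyl sulfone nor epimerise C12.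

Step 11
Reactants: 18 methyl 2-{(3R)-6-[(2S,5R)-5-(hydroxymethyl)-5-methyl-3-oxotetrahydrofuran-2-yl]-5-oxo-1-(phenylsulfonyl)-3-(prop-1-en-2-yl)hexyl}prop-2-enoate
Product: 20 methyl 2-{(3R)-6-[(2S,5R)-5-(iodomethyl)-5-methyl-3-oxotetrahydrofuran-2-yl]-5-oxo-1-(phenylsulfonyl)-3-(prop-1-en-2-yl)hexyl}prop-2-enoate, via primary triflate 19 (not isolated)
Conditions: Tf2O, 2,6-lutidine, CH2Cl2, −78 °C; then Bu4NI, −78 °C to rt
Reagents that add atoms: triflic anhydride, O=S(=O)(OS(=O)(=O)C(F)(F)F)C(F)(F)F (its triflyl group is carried only by 19); tetrabutylammonium iodide, CCCC[N+](CCCC)(CCCC)CCCC.[I-]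
Why: Triflation and in situ Finkelstein-type SN2 displacement by iodide, where the triflate makes substitution at the neopentyl-like carbon possible at low temperature and no stereocentre is touched.

Step 12
Reactants: 20 methyl 2-{(3R)-6-[(2S,5R)-5-(iodomethyl)-5-methyl-3-oxotetrahydrofuran-2-yl]-5-oxo-1-(phenylsulfonyl)-3-(prop-1-en-2-yl)hexyl}prop-2-enoate; 21 carbon monoxide
Product: 22 methyl (1S,5E,8S,12S)-1-methyl-3,10,13-trioxo-8-(prop-1-en-2-yl)-15-oxabicyclo[10.2.1]pentadec-5-ene-5-carboxylate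
Conditions: CO (80 atm), Bu3SnH (1.5 equiv), AIBN (0.3 equiv), benzene (0.003 M), 90 °C
Reagents that add atoms: none
Why: Proposed new method: Bu3Sn• abstracts iodine, the primary radical is captured by CO (about 0.6 M at 80 atm) faster than it is reduced, the nucleophilic acyl radical adds 14-endo to the unsubstituted acrylate terminus, and β-scission of the carbon–sulfur bond of the α-ester radical releases PhSO2• (which takes hydrogen from Bu3SnH and carries the chain) and forms C5=C6 as the more stable E isomer with C7 anti to the ester, all under neutral conditions that leave C1, C8 and C12 untouched, the closest known reactions being Ryu's (n+1) radical carbonylative macrocyclisation of ω-iodoalkyl acrylates and SH2′ allyl transfer from allyl sulfones.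

## Compound list

1 | 5,6-dihydro-2H-pyran-2-one | O=C1C=CCCO1 | starting material
2 | potassium trifluoro(prop-1-en-2-yl)borate | C=C(C)[B-](F)(F)F.[K+] | starting material
3 | (4S)-4-(prop-1-en-2-yl)tetrahydro-2H-pyran-2-one | O=C1C[C@@H](C(C)=C)CCO1 | intermediate
4 | diiodomethane | ICI | starting material
5 | (4S)-6-hydroxy-1-iodo-4-(prop-1-en-2-yl)hexan-2-one (in equilibrium with its cyclic hemiketal) | C=C(C)[C@H](CC(=O)CI)CCO | intermediate
6 | (S)-2-methylglycidol, [(2S)-2-methyloxiran-2-yl]methanol | C[C@@]1(CO1)CO | starting material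
7 | tert-butyl{[(2R)-2-methyloxiran-2-yl]methoxy}diphenylsilane (same spatial arrangement as 6; CIP priority change) | CC(C)(C)[Si](c1ccccc1)(c1ccccc1)OC[C@@]1(C)CO1 | intermediate
8 | lithium acetylide–ethylenediamine complex, LiC≡CH·H2NCH2CH2NH2 | [Li+].[C-]#C.NCCN | starting material
9 | (2R)-1-[(tert-butyldiphenylsilyl)oxy]-2-methylpent-4-yn-2-ol | CC(C)(C)[Si](c1ccccc1)(c1ccccc1)OC[C@@](O)(C)CC#C | intermediate
10 | (5R)-5-{[(tert-butyldiphenylsilyl)oxy]methyl}-5-methyldihydrofuran-3(2H)-one | CC(C)(C)[Si](c1ccccc1)(c1ccccc1)OC[C@@]1(C)CC(=O)CO1 | intermediate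
11 | tert-butyl({(2R)-2-methyl-4-[(trimethylsilyl)oxy]-2,3-dihydrofuran-2-yl}methoxy)diphenylsilane | CC(C)(C)[Si](c1ccccc1)(c1ccccc1)OC[C@@]1(C)CC(O[Si](C)(C)C)=CO1 | intermediate (not isolated)
12 | (2S,5R)-5-{[(tert-butyldiphenylsilyl)oxy]methyl}-2-[(4S)-6-hydroxy-2-oxo-4-(prop-1-en-2-yl)hexyl]-5-methyldihydrofuran-3(2H)-one | CC(C)(C)[Si](c1ccccc1)(c1ccccc1)OC[C@@]1(C)CC(=O)[C@H](CC(=O)C[C@@H](C(C)=C)CCO)O1 | intermediate
13 | (3S)-6-[(2S,5R)-5-{[(tert-butyldiphenylsilyl)oxy]methyl}-5-methyl-3-oxotetrahydrofuran-2-yl]-5-oxo-3-(prop-1-en-2-yl)hexanal | CC(C)(C)[Si](c1ccccc1)(c1ccccc1)OC[C@@]1(C)CC(=O)[C@H](CC(=O)C[C@@H](C(C)=C)CC=O)O1 | intermediate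
14 | methyl acrylate | C=CC(=O)OC | starting material
15 | methyl 2-{(3S)-6-[(2S,5R)-5-{[(tert-butyldiphenylsilyl)oxy]methyl}-5-methyl-3-oxotetrahydrofuran-2-yl]-1-hydroxy-5-oxo-3-(prop-1-en-2-yl)hexyl}prop-2-enoate (both epimers at the carbinol carbon) | CC(C)(C)[Si](c1ccccc1)(c1ccccc1)OC[C@@]1(C)CC(=O)[C@H](CC(=O)C[C@@H](C(C)=C)CC(O)C(=C)C(=O)OC)O1 | intermediate
16 | methyl 2-{(3S)-1-acetoxy-6-[(2S,5R)-5-{[(tert-butyldiphenylsilyl)oxy]methyl}-5-methyl-3-oxotetrahydrofuran-2-yl]-5-oxo-3-(prop-1-en-2-yl)hexyl}prop-2-enoate (both epimers at the acetoxy carbon) | CC(C)(C)[Si](c1ccccc1)(c1ccccc1)OC[C@@]1(C)CC(=O)[C@H](CC(=O)C[C@@H](C(C)=C)CC(OC(C)=O)C(=C)C(=O)OC)O1 | intermediate (not isolated)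
17 | methyl 2-{(3R)-6-[(2S,5R)-5-{[(tert-butyldiphenylsilyl)oxy]methyl}-5-methyl-3-oxotetrahydrofuran-2-yl]-5-oxo-1-(phenylsulfonyl)-3-(prop-1-en-2-yl)hexyl}prop-2-enoate (both epimers at the sulfonyl carbon; 3R is the same spatial arrangement as 3S in 15, sulfur now outranks oxygen) | CC(C)(C)[Si](c1ccccc1)(c1ccccc1)OC[C@@]1(C)CC(=O)[C@H](CC(=O)C[C@@H](C(C)=C)CC(C(=C)C(=O)OC)S(=O)(=O)c2ccccc2)O1 | intermediate
18 | methyl 2-{(3R)-6-[(2S,5R)-5-(hydroxymethyl)-5-methyl-3-oxotetrahydrofuran-2-yl]-5-oxo-1-(phenylsulfonyl)-3-(prop-1-en-2-yl)hexyl}prop-2-enoate | OC[C@@]1(C)CC(=O)[C@H](CC(=O)C[C@@H](C(C)=C)CC(C(=C)C(=O)OC)S(=O)(=O)c2ccccc2)O1 | intermediate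
19 | methyl 2-{(3R)-6-[(2S,5R)-5-methyl-3-oxo-5-({[(trifluoromethyl)sulfonyl]oxy}methyl)tetrahydrofuran-2-yl]-5-oxo-1-(phenylsulfonyl)-3-(prop-1-en-2-yl)hexyl}prop-2-enoate | O=S(=O)(OC[C@@]1(C)CC(=O)[C@H](CC(=O)C[C@@H](C(C)=C)CC(C(=C)C(=O)OC)S(=O)(=O)c2ccccc2)O1)C(F)(F)F | intermediate (not isolated)
20 | methyl 2-{(3R)-6-[(2S,5R)-5-(iodomethyl)-5-methyl-3-oxotetrahydrofuran-2-yl]-5-oxo-1-(phenylsulfonyl)-3-(prop-1-en-2-yl)hexyl}prop-2-enoate | IC[C@@]1(C)CC(=O)[C@H](CC(=O)C[C@@H](C(C)=C)CC(C(=C)C(=O)OC)S(=O)(=O)c2ccccc2)O1 | intermediate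
21 | carbon monoxide | [C-]#[O+] | starting material
22 | methyl (1S,5E,8S,12S)-1-methyl-3,10,13-trioxo-8-(prop-1-en-2-yl)-15-oxabicyclo[10.2.1]pentadec-5-ene-5-carboxylate (CNP0163183.4) | C=C(C)[C@H]1C/C=C(/C(=O)OC)CC(=O)C[C@@]2(C)CC(=O)[C@H](CC(=O)C1)O2 | target

## Step count and risks

Total step count: 12. Longest linear sequence: 10 steps (6 → 7 → 9 → 10 → 12 → 13 → 15 → 17 → 18 → 20 → 22; steps 3 to 12).

The three steps most likely to fail:

Step 12 (carbonylative ring closure). Sulfonyl radicals may move the sulfone to the conjugated primary position before the acyl radical cyclises, or the chain may be inefficient at high dilution. The fallback replaces fragmentation by radical addition–reduction followed by ionic elimination; it sets out from 16 (isolated in this variant) and comes back at 22. HF·pyridine gives methyl 2-{(3S)-1-acetoxy-6-[(2S,5R)-5-(hydroxymethyl)-5-methyl-3-oxotetrahydrofuran-2-yl]-5-oxo-3-(prop-1-en-2-yl)hexyl}prop-2-enoate F5. Tf2O/2,6-lutidine then Bu4NI gives methyl 2-{(3S)-1-acetoxy-6-[(2S,5R)-5-(iodomethyl)-5-methyl-3-oxotetrahydrofuran-2-yl]-5-oxo-3-(prop-1-en-2-yl)hexyl}prop-2-enoate F6. (Me3Si)3SiH, AIBN and CO (80 atm, 0.003 M, 90 °C) close the ring by 14-endo Giese addition to methyl (1S,8S,12S)-6-acetoxy-1-methyl-3,10,13-trioxo-8-(prop-1-en-2-yl)-15-oxabicyclo[10.2.1]pentadecane-5-carboxylate F7. A short DBU treatment at 0 °C eliminates acetic acid to 22; the exposure is kept short because base can epimerise C12.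

Step 6 (radical union and C12 configuration). The α-keto radical from 5 can close 6-endo onto its own isopropenyl group, and the facial bias of the silyloxymethyl group against a methyl group may be modest. The fallback puts the radical on the furanone instead; it sets out from 3 and 11 and comes back at 12. MeLi (1 equiv, −78 °C) opens 3 to (4S)-6-hydroxy-4-(prop-1-en-2-yl)hexan-2-one F1. LiN(iPr)2/Me3SiCl at −78 °C gives the kinetic enol silane (4S)-4-(prop-1-en-2-yl)-2,6-bis[(trimethylsilyl)oxy]hex-1-ene F2. NBS at −78 °C converts 11 into (5R)-2-bromo-5-{[(tert-butyldiphenylsilyl)oxy]methyl}-5-methyldihydrofuran-3(2H)-one F3. Et3B/air adds the C12 radical of F3 to F2 anti to the silyloxymethyl group (bromine-atom transfer, loss of Me3SiBr), and dilute acid gives 12.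

Step 11 (iodide at the neopentyl-like carbon). Displacement may be slow, or the ring oxygen may participate and expand the ring. The fallback avoids substitution at carbon; it sets out from 18 and comes back at 22. PhOC(S)Cl/pyridine gives methyl 2-{(3R)-6-[(2S,5R)-5-methyl-3-oxo-5-{[(phenoxycarbonothioyl)oxy]methyl}tetrahydrofuran-2-yl]-5-oxo-1-(phenylsulfonyl)-3-(prop-1-en-2-yl)hexyl}prop-2-enoate F4. Under the conditions of step 12 (toluene, 100 °C) Bu3Sn• adds to sulfur, the carbon–oxygen bond fragments to the same primary radical, and carbonylation and ring closure follow as before.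

## Further compounds

F1 | step 6 | (4S)-6-hydroxy-4-(prop-1-en-2-yl)hexan-2-one | CC(=O)C[C@@H](C(C)=C)CCO
F2 | step 6 | (4S)-4-(prop-1-en-2-yl)-2,6-bis[(trimethylsilyl)oxy]hex-1-ene | C=C(O[Si](C)(C)C)C[C@@H](C(C)=C)CCO[Si](C)(C)C
F3 | step 6 | (5R)-2-bromo-5-{[(tert-butyldiphenylsilyl)oxy]methyl}-5-methyldihydrofuran-3(2H)-one (both C2 epimers) | CC(C)(C)[Si](c1ccccc1)(c1ccccc1)OC[C@@]1(C)CC(=O)C(Br)O1
F4 | step 11 | methyl 2-{(3R)-6-[(2S,5R)-5-methyl-3-oxo-5-{[(phenoxycarbonothioyl)oxy]methyl}tetrahydrofuran-2-yl]-5-oxo-1-(phenylsulfonyl)-3-(prop-1-en-2-yl)hexyl}prop-2-enoate | S=C(Oc1ccccc1)OC[C@@]1(C)CC(=O)[C@H](CC(=O)C[C@@H](C(C)=C)CC(C(=C)C(=O)OC)S(=O)(=O)c2ccccc2)O1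
F5 | step 12 | methyl 2-{(3S)-1-acetoxy-6-[(2S,5R)-5-(hydroxymethyl)-5-methyl-3-oxotetrahydrofuran-2-yl]-5-oxo-3-(prop-1-en-2-yl)hexyl}prop-2-enoate | OC[C@@]1(C)CC(=O)[C@H](CC(=O)C[C@@H](C(C)=C)CC(OC(C)=O)C(=C)C(=O)OC)O1
F6 | step 12 | methyl 2-{(3S)-1-acetoxy-6-[(2S,5R)-5-(iodomethyl)-5-methyl-3-oxotetrahydrofuran-2-yl]-5-oxo-3-(prop-1-en-2-yl)hexyl}prop-2-enoate | IC[C@@]1(C)CC(=O)[C@H](CC(=O)C[C@@H](C(C)=C)CC(OC(C)=O)C(=C)C(=O)OC)O1
F7 | step 12 | methyl (1S,8S,12S)-6-acetoxy-1-methyl-3,10,13-trioxo-8-(prop-1-en-2-yl)-15-oxabicyclo[10.2.1]pentadecane-5-carboxylate (mixture at C5 and C6) | C=C(C)[C@H]1CC(OC(C)=O)C(C(=O)OC)CC(=O)C[C@@]2(C)CC(=O)[C@H](CC(=O)C1)O2
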